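**Retrosynthetic overview**
- The target comes from hydrogenolysis of a tri-O-benzyl dimer; the C4–C8 bond is cut to a 2,3-cis flavan-4-yl cation of the upper unit (the presumed extension unit) and free (−)-epicatechin (the starter unit, bought).
- The cation comes from a 4β-methoxy ether, made via a 3,4-oxirane cis to the 2-aryl group from a trans-bromohydrin and a trans-3-bromoflavanone; oxirane closure inverts C3 and turns the easy 2,3-trans series into 2,3-cis.
- The (2S)-flavanone comes from a 2'-hydroxychalcone by a catalytic enantioselective, chalcone-isomerase-type oxa-Michael closure, which sets C2; C3 and C4 then follow from C2.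
- The chalcone comes from a Claisen–Schmidt condensation of two benzyl-protected aromatic building blocks.
- Ring order: rings A and B of the upper unit and the whole lower unit are bought; the only ring built is ring C of the upper unit (step 2).

Assumption: acetophenone 1 is taken as a catalogue compound (otherwise one benzylation of 2,4,6-trihydroxyacetophenone gives it).
Assumption: the thiourea is used as the pseudo-enantiomer (quinidine- or quinine-derived) that gives the (2S)-flavanone, the sense being checked by CD against the (2S)-naringenin series.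

**Step 1**
Reactants: 1 1-[2,4-bis(benzyloxy)-6-hydroxyphenyl]ethan-1-one; 2 4-(benzyloxy)benzaldehyde
Product: 3 (E)-1-[2,4-bis(benzyloxy)-6-hydroxyphenyl]-3-[4-(benzyloxy)phenyl]prop-2-en-1-one
Conditions: KOH (50% aq.), EtOH, 25 °C, 36 h; acidify to pH 5; recrystallise (removes any racemic flavanone)
Reagents that add atoms: none
Why: Claisen–Schmidt (crossed aldol) condensation in which the acetophenone enolate adds to the non-enolisable aldehyde and E1cB dehydration gives the (E)-enone, the chelated 2'-phenoxide keeping the product open-chain in strong base.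

**Step 2**
Reactants: 3 (E)-1-[2,4-bis(benzyloxy)-6-hydroxyphenyl]-3-[4-(benzyloxy)phenyl]prop-2-en-1-one
Product: 4 (2S)-5,7-bis(benzyloxy)-2-[4-(benzyloxy)phenyl]chroman-4-one
Conditions: 9-epi-quinidine- or 9-epi-quinine-derived N-[3,5-bis(trifluoromethyl)phenyl]-N'-(6'-methoxycinchonan-9-yl)thiourea (10 mol %, pseudo-enantiomer chosen for 2S), toluene, 4 Å molecular sieves, 25 °C, 72 h; recrystallise to ≥98% ee
Reagents that add atoms: none
Why: Proposed new method: chalcone-isomerase-mimetic 6-endo-trig intramolecular oxa-Michael addition in which the quinuclidine nitrogen acts as general base on the hydrogen-bonded 2'-OH while the thiourea binds the enone carbonyl, so the phenoxide is delivered to one enantiotopic face of C-β and C2 is set as (S) under catalyst control (the 6'-benzyloxy group twists the chalcone and makes closure downhill); the closest known reaction type is the cinchona-thiourea-catalysed enantioselective cyclisation of 2'-hydroxychalcones and their α-carboxylated analogues to flavanones, not yet shown for a 4',6'-dialkoxy substrate with an electron-rich ring B.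

**Step 3**
Reactants: 4 (2S)-5,7-bis(benzyloxy)-2-[4-(benzyloxy)phenyl]chroman-4-one
Product: 6 (2R,3R)-5,7-bis(benzyloxy)-2-[4-(benzyloxy)phenyl]-3-bromochroman-4-one, via silyl enol ether 5 (not isolated)
Conditions: TMSOTf (1.3 equiv), Et3N (2 equiv), CH2Cl2, 0 °C; then NBS (1.05 equiv), THF, −78 °C; short silica plug, use at once
Reagents that add atoms: trimethylsilyl trifluoromethanesulfonate C[Si](C)(C)OS(=O)(=O)C(F)(F)F (silyl group, present in 5 only); N-bromosuccinimide O=C1CCC(=O)N1Br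
Why: Soft enolisation gives the silyl enol ether without the retro-oxa-Michael ring opening that metal enolates of flavanones suffer, and electrophilic α-bromination of the silyl enol ether by NBS occurs anti to the 2-aryl group to give the diequatorial 2,3-trans bromide with C2 untouched.

**Step 4**
Reactants: 6 (2R,3R)-5,7-bis(benzyloxy)-2-[4-(benzyloxy)phenyl]-3-bromochroman-4-one
Product: 9 (2R,3R,4S)-5,7-bis(benzyloxy)-2-[4-(benzyloxy)phenyl]-4-methoxychroman-3-ol, via bromohydrin 7 (not isolated), via cis-epoxide 8 (not isolated)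
Conditions: NaBH4 (1.5 equiv), THF/MeOH (1:1), −20 → 0 °C; then K2CO3 (3 equiv), MeOH, 0 → 25 °C
Reagents that add atoms: methanol CO
Why: Hydride adds axially to the C4 carbonyl (as in borohydride reductions of dihydroflavonols) to give the 2,3-trans-3,4-trans bromohydrin, whose C4 alkoxide displaces the anti bromide by intramolecular SN2 (Williamson-type epoxide closure) with inversion at C3 so that the oxirane lies cis to the 2-aryl group, and this very electron-rich benzylic oxirane is then opened by methanol at C4 trans to the C3 oxygen (SN1-like epoxide solvolysis) to give the 2,3-cis-3,4-trans ether.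

**Step 5**
Reactants: 9 (2R,3R,4S)-5,7-bis(benzyloxy)-2-[4-(benzyloxy)phenyl]-4-methoxychroman-3-ol; 10 (−)-epicatechin
Product: 11 5,7,4'-tri-O-benzyl-(−)-epiafzelechin-(4β→8)-(−)-epicatechin
Conditions: 10 (4 equiv), BF3·OEt2 (1.5 equiv), THF/CH2Cl2 (1:1), −30 → 0 °C, N2; aq. NaHCO3; Sephadex LH-20 (removes the 4→6 isomer, recovers excess 10)
Reagents that add atoms: none
Why: Biomimetic Friedel–Crafts-type capture of the flavan-4-yl cation (quinone-methide-type extension unit) by the phloroglucinol ring A of the free-phenolic starter unit, which out-competes the benzylated ring A of 9 and reacts mainly at C8; attack anti to the axial 3-OH of the 2,3-cis cation sets C4 as 4β (4R).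

**Step 6**
Reactants: 11 5,7,4'-tri-O-benzyl-(−)-epiafzelechin-(4β→8)-(−)-epicatechin
Product: 12 (−)-epiafzelechin-(4β→8)-(−)-epicatechin
Conditions: H2 (1 atm), Pd(OH)2/C (20 wt %), THF/MeOH (1:1), 25 °C, 3 h; filter, Sephadex LH-20, lyophilise
Reagents that add atoms: none
Why: Heterogeneous hydrogenolysis of the three benzyl ethers under neutral conditions, which touches no stereocenter and leaves the interflavan bond intact.

**Compound list**
1 | 1-[2,4-bis(benzyloxy)-6-hydroxyphenyl]ethan-1-one | CC(=O)c1c(O)cc(OCc2ccccc2)cc1OCc1ccccc1 | starting material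
2 | 4-(benzyloxy)benzaldehyde | O=Cc1ccc(OCc2ccccc2)cc1 | starting material
3 | (E)-1-[2,4-bis(benzyloxy)-6-hydroxyphenyl]-3-[4-(benzyloxy)phenyl]prop-2-en-1-one | O=C(/C=C/c1ccc(OCc2ccccc2)cc1)c1c(O)cc(OCc2ccccc2)cc1OCc1ccccc1 | intermediate
4 | (2S)-5,7-bis(benzyloxy)-2-[4-(benzyloxy)phenyl]chroman-4-one | O=C1C[C@@H](c2ccc(OCc3ccccc3)cc2)Oc2cc(OCc3ccccc3)cc(OCc3ccccc3)c21 | intermediate
5 | (2S)-5,7-bis(benzyloxy)-2-[4-(benzyloxy)phenyl]-4-(trimethylsilyloxy)-2H-chromene | C[Si](C)(C)OC1=C[C@@H](c2ccc(OCc3ccccc3)cc2)Oc2cc(OCc3ccccc3)cc(OCc3ccccc3)c21 | intermediate (not isolated)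
6 | (2R,3R)-5,7-bis(benzyloxy)-2-[4-(benzyloxy)phenyl]-3-bromochroman-4-one (2,3-trans) | O=C1[C@H](Br)[C@@H](c2ccc(OCc3ccccc3)cc2)Oc2cc(OCc3ccccc3)cc(OCc3ccccc3)c21 | intermediate
7 | (2R,3S,4R)-5,7-bis(benzyloxy)-2-[4-(benzyloxy)phenyl]-3-bromochroman-4-ol (2,3-trans-3,4-trans) | O[C@H]1[C@H](Br)[C@@H](c2ccc(OCc3ccccc3)cc2)Oc2cc(OCc3ccccc3)cc(OCc3ccccc3)c21 | intermediate (not isolated)
8 | (2R,3R,4R)-5,7-bis(benzyloxy)-2-[4-(benzyloxy)phenyl]-3,4-epoxychroman (oxirane cis to the 2-aryl group) | O1[C@@H]2[C@H]1c1c(OCc3ccccc3)cc(OCc3ccccc3)cc1O[C@@H]2c1ccc(OCc2ccccc2)cc1 | intermediate (not isolated)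
9 | (2R,3R,4S)-5,7-bis(benzyloxy)-2-[4-(benzyloxy)phenyl]-4-methoxychroman-3-ol (2,3-cis-3,4-trans; 4β-methoxy-tri-O-benzyl-epiafzelechin) | CO[C@@H]1[C@@H](O)[C@@H](c2ccc(OCc3ccccc3)cc2)Oc2cc(OCc3ccccc3)cc(OCc3ccccc3)c21 | intermediate
10 | (−)-epicatechin, (2R,3R)-2-(3,4-dihydroxyphenyl)chroman-3,5,7-triol | O[C@@H]1Cc2c(O)cc(O)cc2O[C@@H]1c1ccc(O)c(O)c1 | starting material
11 | 5,7,4'-tri-O-benzyl-(−)-epiafzelechin-(4β→8)-(−)-epicatechin; upper unit (2R,3R,4R), lower unit (2R,3R) | c1ccccc1COc1ccc([C@H]2Oc3cc(OCc4ccccc4)cc(OCc4ccccc4)c3[C@H](c3c(O)cc(O)c4c3O[C@H](c3ccc(O)c(O)c3)[C@H](O)C4)[C@H]2O)cc1 | intermediate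
12 | (−)-epiafzelechin-(4β→8)-(−)-epicatechin; upper unit (2R,3R,4R), lower unit (2R,3R) | Oc1ccc([C@H]2Oc3cc(O)cc(O)c3[C@H](c3c(O)cc(O)c4c3O[C@H](c3ccc(O)c(O)c3)[C@H](O)C4)[C@H]2O)cc1 | target

**Totals**
Total step count: 6. Longest linear sequence: 6 steps (1 and 2 to 12).

**Steps most likely to fail**

Step 2. The enantioselective ring closure may be slow, stop at an equilibrium mixture, or give low ee because closure is reversible under the basic catalyst. The fallback sets out from 3 and comes back at 4. Chalcone 3 is cyclised without stereocontrol (NaOAc, EtOH, reflux) to the racemic flavanone rac-5,7-bis(benzyloxy)-2-[4-(benzyloxy)phenyl]chroman-4-one F1. F1 is then resolved kinetically by asymmetric transfer hydrogenation with RuCl[(R,R)-TsDPEN](p-cymene) (1 mol %) and HCO2H/Et3N (5:2) in EtOAc at 25 °C to about 55% conversion. The (2R)-ketone is expected to be the fast-reacting enantiomer and is reduced to the cis-alcohol (2R,4R)-5,7-bis(benzyloxy)-2-[4-(benzyloxy)phenyl]chroman-4-ol F2, which is removed by chromatography. The unreacted (2S)-ketone is 4.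

Step 4. The hydride may attack from the other face, giving a 3,4-cis bromohydrin that cannot close. Base may also eliminate HBr to the flavone, or the oxirane may rearrange instead of being trapped. The fallback sets out from 4 and comes back at 9; it sets C3 by hydride delivery to a 3-ketone and brings in the C4 oxygen by benzylic oxidation instead of by SN2 inversion.
- Ketone 4 is reduced (NaBH4, THF/MeOH, 0 °C) to (2S,4S)-5,7-bis(benzyloxy)-2-[4-(benzyloxy)phenyl]chroman-4-ol F3.
- F3 is dehydrated (TsOH cat., toluene, 60 °C) to (2S)-5,7-bis(benzyloxy)-2-[4-(benzyloxy)phenyl]-2H-chromene F4.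
- Hydroboration–oxidation (BH3·THF, then H2O2/NaOH) anti to the 2-aryl group gives the 2,3-trans alcohol 5,7,4'-tri-O-benzyl-(+)-afzelechin F5.
- Dess–Martin periodinane in wet CH2Cl2 gives (2R)-5,7-bis(benzyloxy)-2-[4-(benzyloxy)phenyl]chroman-3-one F6, used at once.
- LiBH(s-Bu)3 (L-Selectride) in THF at −78 °C delivers hydride anti to the 2-aryl group and gives 5,7,4'-tri-O-benzyl-(−)-epiafzelechin F7.
- DDQ in CH2Cl2/MeOH at 25 °C oxidises C4 and methanol adds trans to the 3-OH, which gives 9.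

Step 5. The free-phenolic nucleophile can also react at C6, the product can be alkylated again to trimers, and 9 can self-condense through its own ring A. The fallback sets out from 10 (with 9) and comes back at 12, replacing steps 5 and 6. Compound 10 is benzylated on its four phenols (BnBr, K2CO3, DMF, 0 → 25 °C) to 5,7,3',4'-tetra-O-benzyl-(−)-epicatechin F8. Ether 9 is coupled with F8 (4 equiv) using TMSOTf in CH2Cl2 at −78 °C, which gives only the C8-linked 5,7,4'-tri-O-benzyl-(−)-epiafzelechin-(4β→8)-5,7,3',4'-tetra-O-benzyl-(−)-epicatechin F9. Global hydrogenolysis (H2, Pd(OH)2/C, THF/MeOH) gives 12.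

**Further compounds**
F1 | step 2 | rac-5,7-bis(benzyloxy)-2-[4-(benzyloxy)phenyl]chroman-4-one (racemate) | O=C1CC(c2ccc(OCc3ccccc3)cc2)Oc2cc(OCc3ccccc3)cc(OCc3ccccc3)c21
F2 | step 2 | (2R,4R)-5,7-bis(benzyloxy)-2-[4-(benzyloxy)phenyl]chroman-4-ol | O[C@@H]1C[C@H](c2ccc(OCc3ccccc3)cc2)Oc2cc(OCc3ccccc3)cc(OCc3ccccc3)c21
F3 | step 4 | (2S,4S)-5,7-bis(benzyloxy)-2-[4-(benzyloxy)phenyl]chroman-4-ol | O[C@H]1C[C@@H](c2ccc(OCc3ccccc3)cc2)Oc2cc(OCc3ccccc3)cc(OCc3ccccc3)c21
F4 | step 4 | (2S)-5,7-bis(benzyloxy)-2-[4-(benzyloxy)phenyl]-2H-chromene | C1=C[C@@H](c2ccc(OCc3ccccc3)cc2)Oc2cc(OCc3ccccc3)cc(OCc3ccccc3)c21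
F5 | step 4 | (2R,3S)-5,7-bis(benzyloxy)-2-[4-(benzyloxy)phenyl]chroman-3-ol (tri-O-benzyl-afzelechin) | O[C@H]1Cc2c(OCc3ccccc3)cc(OCc3ccccc3)cc2O[C@@H]1c1ccc(OCc2ccccc2)cc1
F6 | step 4 | (2R)-5,7-bis(benzyloxy)-2-[4-(benzyloxy)phenyl]chroman-3-one | O=C1Cc2c(OCc3ccccc3)cc(OCc3ccccc3)cc2O[C@@H]1c1ccc(OCc2ccccc2)cc1
F7 | step 4 | (2R,3R)-5,7-bis(benzyloxy)-2-[4-(benzyloxy)phenyl]chroman-3-ol (tri-O-benzyl-epiafzelechin) | O[C@@H]1Cc2c(OCc3ccccc3)cc(OCc3ccccc3)cc2O[C@@H]1c1ccc(OCc2ccccc2)cc1
F8 | step 5 | (2R,3R)-5,7-bis(benzyloxy)-2-[3,4-bis(benzyloxy)phenyl]chroman-3-ol (tetra-O-benzyl-epicatechin) | O[C@@H]1Cc2c(OCc3ccccc3)cc(OCc3ccccc3)cc2O[C@@H]1c1ccc(OCc2ccccc2)c(OCc2ccccc2)c1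
F9 | step 5 | 5,7,4'-tri-O-benzyl-(−)-epiafzelechin-(4β→8)-5,7,3',4'-tetra-O-benzyl-(−)-epicatechin | c1ccccc1COc1ccc([C@H]2Oc3cc(OCc4ccccc4)cc(OCc4ccccc4)c3[C@H](c3c(OCc5ccccc5)cc(OCc5ccccc5)c4c3O[C@H](c3ccc(OCc5ccccc5)c(OCc5ccccc5)c3)[C@H](O)C4)[C@H]2O)cc1
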